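The product is monomer in chains, and what you want from each flask is the share of free monomer that ends as side product instead.

all flasks: free monomer 0.069 M

| charge | initiator | impurity | remark | time |
|---|---|---|---|---|
| south-east | 1 mol% | 0.10 mM | run made earlier |  |
| east | 1 mol% | 0.30 mM | run made earlier |  |
| gamma | 1 mol% | 0.15 mM |  | 12 h |
| epsilon | 1.5 mol% | 0.15 mM |  | 12 h |
| delta | 2.2 mol% | 0.15 mM |  | 12 h |

| run | time / h | monomer in chains / % | free monomer / % |
|---|---|---|---|
| south-east | 0.167 | 4.5 | 94.5 |
| south-east | 0.500 | 33.2 | 67.2 |
| south-east | 0.833 | 59.7 | 38.4 |
| south-east | 1.33 | 83.3 | 14.3 |
| south-east | 2.00 | 94.0 | 2.6 |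
| south-east | 2.50 | 96.2 | 1.3 |
| east | 0.200 | 4.9 | 95.2 |
| east | 0.333 | 12.0 | 87.5 |
| east | 0.500 | 23.2 | 76.2 |
| east | 0.833 | 46.8 | 51.4 |
| east | 1.33 | 71.8 | 24.9 |
| east | 2.50 | 92.3 | 3.4 |

(scatter of a reading: 0.3 percentage points)

- percentages count the free monomer that a species holds: one side product counts as two
- the numbers in the tables scatter by 0.3 percentage points (one standard deviation)
- no earlier run changes the charge of initiator; that part of a forecast is a guess
- a reading or a percentage of monomer in chains counts all its forms, free or not

1. which of the two there is more of at the end, counted by the free monomer in each, gamma (monomer in chains / side product)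
2. which of the two there is more of at the end, counted by the free monomer in each, epsilon (monomer in chains / side product)
3. which of the two there is more of at the end, counted by the free monomer in each, delta (monomer in chains / side product)
4. final monomer in chains, as a percentage of the free monomer charged, in gamma
5. final monomer in chains, as a percentage of the free monomer charged, in epsilon
6. final monomer in chains, as a percentage of the free monomer charged, in delta

Read the runs as a ladder of times. On the bottom rung I put the impurity, assuming it kills initiator one for one, so the working amount is the active charge, initiator charged minus impurity: 0.590 mM in south-east, 0.390 mM in east. The late first-order decay constants of free monomer read 2.54 h⁻¹ and 1.70 h⁻¹, a ratio of 1.49 against 1.51 for the active charges.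

Next rung: in south-east that constant starts near 0.339 h⁻¹ up to 0.167 h, so active centres build up during the run. Scaled to gamma's active charge of 0.540 mM, the late constant gives a half-life of 0.298 h, and by my reckoning hardly any free monomer remains in gamma at 12 h. Top rung: the missing share in south-east reads 3.40% at 2.00 h and 2.50% at 2.50 h, with no growth, so I let chains stand.

What remains is the ratio of two rates, a selectivity factor, which I read here as a share over each run up to its last reading. I assume free monomer cancels from it and chain growth scales with active charge. The last readings put the missing share of the free monomer consumed at 2.53% in south-east and 4.45% in east, each with the scatter of its readings. Multiplied by active charge, these give 0.0149 mM and 0.0174 mM, mean 0.0162 mM. This is the loss scale, side-product share of consumed free monomer times active charge. Dividing it by active charge, I expect monomer in chains at 97.0% in gamma, 98.2% in epsilon and 98.8% in delta, the last two being guesses about initiator.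

The forecast names monomer in chains in gamma, monomer in chains in epsilon and monomer in chains in delta, at 96.3%, 97.2% and 97.8%, each lower than mine , and holds that “chains dominate in every charge”.

    free monomer + initiator → living end + monomer in chains (k = 0.00390 M⁻¹ s⁻¹)
    free monomer + living end → monomer in chains + living end, rate k2*[living end]*[free monomer] (k = 1.90 M⁻¹ s⁻¹)
    initiator + impurity → spent initiator (k = 880 M⁻¹ s⁻¹)
    crystals ⇌ monomer in chains, rate k4*(cs4 - [monomer in chains]) while solid is left; crystals form when [monomer in chains] > cs4 (solubility = 42.0 mM, k = 0.00630 s⁻¹)
    free monomer + monomer in chains → side product (k = 2.20 × 10⁻⁴ M⁻¹ s⁻¹)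

The flasks give monomer in chains in gamma, monomer in chains in epsilon and monomer in chains in delta, at 97.2%, 97.9% and 98.3%, with side product at 2.84%, 2.15% and 1.69%. In epsilon at 0.552 h, free monomer is used 78 times as fast by the path to chains as by the path to side product. That side path in epsilon has >99.9% of its turnover up to 12 h behind it after 6.00 h. The loss scale over gamma's active charge gives 3.00%. A neighbour like epsilon with 0.38 mol% of initiator has an active charge of 0.112 mM, where the loss scale gives 14.5%, and at 12.0 h that flask holds 7.57% side product.

All runs stem from a simulated flask from invented constants, and the scatter is random.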